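- In charge per minute, the first slope of Imd2 read 0.754 min⁻¹ in the south run. Imd takes up Ptn to give Imd2, and Imd2 takes up Ptn to give Imd3.

| setting | north | south | flask |
|---|---|---|---|
| Imd | 0.19 M | 0.19 M | 0.19 M |
| Ptn | 0.38 M | 0.38 M | 0.380 M |
| Tsp | 9.5 mM | 9.5 mM | 9.50 mM |
| Tsp2 | 0.095 M | 0.38 M | 0.190 M |
| remark | run made earlier | run made earlier |  |
| time |  |  | 5.0 min |

| run | time / min | Imd2 / % | Imd3 / % |
|---|---|---|---|
| north | 0.417 | 21.8 | 3.7 |
| north | 0.833 | 23.9 | 9.9 |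
| north | 1.33 | 19.9 | 16.2 |
| north | 1.50 | 19.3 | 18.3 |
| north | 2.00 | 15.8 | 23.2 |
| north | 2.50 | 13.9 | 26.2 |
| north | 3.00 | 10.8 | 29.2 |
| south | 0.167 | 12.6 | 1.6 |
| south | 0.500 | 20.4 | 4.8 |
| south | 0.833 | 19.4 | 8.6 |
| south | 1.33 | 15.7 | 14.1 |
| south | 2.00 | 12.1 | 19.5 |
| south | 2.50 | 9.6 | 22.8 |
| south | 3.00 | 7.5 | 24.1 |

(each reading ± 0.3 percentage points)

- equivalents of Ptn to Imd, everything else as given, that leave most Imd2 at 5.0 min
- the amount of Imd2 then, in percent of the Imd charged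
- the amount of Imd2 with the amounts as given



- The knee came early. The highest Imd2 reading was 23.9 % at 0.833 min in north, and 20.4 % at 0.500 min in south, which is lower.
- In north, Imd3 crossed Imd2 at about 1.56 min.
- After that, Imd2 in north fell with an apparent pseudo-first-order constant of 0.387 min⁻¹, as read. The north readings showed no level yet.
- I replaced the falling c(Ptn) by its mean. Counting just the two forms I could read, one Ptn in Imd2 and two in Imd3, I put the mean at 0.261 M, and the ends lay 4.84 % from it.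
- The fall constant per molar of Ptn, as read in north, was therefore 1.48 M⁻¹ min⁻¹.
- The flask's Tsp2 lies midway between the runs on a log scale, so I began from 9.00 % at 3.00 min. With north's last c(Ptn), my curve reached 4.31 % at 5.0 min.
- The forecast said 4 %, and 8.5 % at 0.7 equiv: “Less Ptn lowers the plateau but greatly slows Imd2 loss”.
- The flask gave 5.91 %, and 14.1 % at 0.633 equiv.

    Imd + Ptn ⇌ Lvg + Imd2 (K = 36.0, k = 0.0500 M⁻¹ s⁻¹)
    Imd2 + Ptn ⇌ Lvg + Imd3 (K = 8.70, k = 0.0340 M⁻¹ s⁻¹)
    Imd2 + Tsp → Imd2.Tsp (k = 0.450 M⁻¹ s⁻¹)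
    Tsp2 + Imd → Tsp2.Imd (k = 0.0420 M⁻¹ s⁻¹)
    Lvg + Imd ⇌ Lvg.Imd, settled at all times (K = 270 M⁻¹)

- From 2.50 min to 5.00 min, the flask's Imd2 fell from 11.9 % to 5.91 %. With mean c(Ptn) 0.242 M, that is 1.16 M⁻¹ min⁻¹ against my 1.48 M⁻¹ min⁻¹.
- In the neighbour flask with 0.76 M of Imd, c(Ptn) ended at 0.0160 M. At that c(Ptn), my constant gives a half-life of 29.3 min, and Imd2 in that flask stood at 20.2 %.
- The flask had not come to rest. From 5.00 min to 50.0 min, my constant gives a half-life near 2.27 min, yet Imd2 moved 0.63 percentage points, to 5.28 %, while Imd3 climbed from 33.9 % to 47.0 %.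

Readings and results are calculated for an exercise; the scatter is artificial.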